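The readings are simulated on assumed constants; noise was put on by code.

In a one-step world, where a single step gave both links and isomer, the two would rise in a fixed ratio, so I first asked whether this flask is such a world.

| flask | solid first end groups | second end groups | third end groups | remark | time |
|---|---|---|---|---|---|
| delta | 20 mM | 0.95 equiv | 0.50 equiv | run made earlier |  |
| eta | 20 mM | 0.64 equiv | 0.50 equiv | run made earlier |  |
| gamma | 20 mM | 1.4 equiv | 0.50 equiv | run made earlier |  |
| theta | 10 mM | 0.95 equiv | 0.50 equiv | run made earlier |  |
| ochre | 20 mM | 0.950 equiv | 0.500 equiv (fed, over 2.0 h) | all else is in the flask from the start; the feed brings no volume worth counting | 2.5 h |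
| amber | 20 mM | 0.950 equiv (fed, over 2.0 h) | 0.500 equiv | all else is in the flask from the start; the feed brings no volume worth counting | 2.5 h |
| green | 20 mM | 0.950 equiv | 0.500 equiv | everything together at the start | 2.5 h |
| teal | 20 mM | 0.950 equiv (in portions, 4, over 2.0 h) | 0.500 equiv | first portion at the start, last at 2.0 h | 2.5 h |
| grey | 20 mM | 0.950 equiv | 0.500 equiv (fed, over 12 min) | all else is in the flask from the start; the feed brings no volume worth counting | 2.5 h |

delta run (percent of the solid first end groups charged)

| time / h | isomer of the product / % | links / % |
|---|---|---|
| 0.500 | 0 | 6.8 |
| 1.00 | 2.6 | 17.5 |
| 1.50 | 4.7 | 24.5 |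
| 2.00 | 7.0 | 29.0 |
| 2.50 | 9.4 | 32.0 |

eta run (percent of the solid first end groups charged)

| time / min | isomer of the product / % | links / % |
|---|---|---|
| 20.0 | 0 | 2.0 |
| 40.0 | 0.6 | 4.7 |
| 50.0 | 0.3 | 5.9 |
| 80.0 | 1.5 | 8.8 |
| 90.0 | 2.0 | 9.1 |

gamma run (percent of the solid first end groups charged)

| time / min | isomer of the product / % | links / % |
|---|---|---|
| 8.00 | 0 | 1.0 |
| 25.0 | 0.5 | 8.7 |
| 40.0 | 1.5 | 16.0 |
| 60.0 | 3.4 | 25.8 |
| 90.0 | 6.8 | 38.6 |

theta run (percent of the solid first end groups charged)

| time / min | isomer of the product / % | links / % |
|---|---|---|
| 8.00 | 0 | 1.1 |
| 15.0 | 0 | 3.1 |
| 25.0 | 0.2 | 6.6 |
| 50.0 | 1.5 | 16.4 |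
| 90.0 | 4.9 | 28.3 |

(each reading ± 0.3 percentage points)

- given per volume of solution although it is solid: solid first end groups
- reactions considered so far: first end groups + second end groups -> links; second end groups + third end groups -> links of the second sort; solid first end groups <-> first end groups; links <-> isomer of the product; second end groups -> decomposed reagent
- at the start none of the solid first end groups is in solution

- the flask that comes out highest in amount of isomer of the product, in percent of the solid first end groups charged; "all alike" if 1.5 percentage points covers them all (ochre / amber / green / teal / grey / all alike)
- amount of isomer of the product at the end, in percent of the solid first end groups charged, ochre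
- amount of isomer of the product at the end, in percent of the solid first end groups charged, amber
- amount of isomer of the product at the end, in percent of the solid first end groups charged, green
- amount of isomer of the product at the end, in percent of the solid first end groups charged, teal
- amount of isomer of the product at the end, in percent of the solid first end groups charged, grey

Delta says it is not. Between 1.00 h and 2.50 h, links rose by a factor of 1.83, yet isomer rose by a factor of 3.62. That clears up once isomer is seen to grow from links, so I integrated its rate and counted link-hours, the links fraction summed over time. Delta's readings gave:

link-hours = 0.469 h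

turnover = isomer / link-hours = 0.200 /h

This turnover, isomer gained per link-hour up to the end time, is a net pseudo-first-order constant, read with the scatter of the readings. At 1.00 h the same ratio read 0.334 /h, so I used it only at the end time.

The links' height I took from the excess of second over third end groups, as fractions of the charge, 0.450. Eta reached 11.1% of links plus isomer on an excess of 0.140, and gamma 45.4% on 0.900. Links then start when the second end groups added pass the third, and I drew a straight rise to that height:

amber: onset 1.05 h, isomer 6.53%

teal: onset at the third portion, 1.33 h, isomer 5.26%

The forecast named ochre and gave 12% for ochre, 3.7% for amber, 9.4% for green, 3.5% for teal and 9.8% for grey, on the ground that “third end groups act as a fast scavenger”. My amber and teal stood above its figures.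

The flasks gave 11.3% for ochre, 6.08% for amber, 9.03% for green, 5.18% for teal and 9.05% for grey. So ochre led by 2.2 percentage points over the next flask, against a margin of 1.5 points, and amber ended above the forecast's range.

    first end groups + second end groups → links (k = 3.60 /M/min)
    second end groups + third end groups → links of the second sort (k = 23.0 /M/min)
    solid first end groups ⇌ first end groups, rate k3*(cs3 - [first end groups]) while solid is left; crystals form when [first end groups] > cs3 (solubility = 16.0 mM, k = 0.0100 /min)
    links ⇌ isomer of the product (K = 0.410, k = 0.00610 /min)
    second end groups → decomposed reagent (k = 3.20 × 10⁻⁴ /min)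

Teal's 5.18% stood against the 5.26% from 0.200 /h. In teal the relaxation half-life of links and isomer, both ways together, was 0.551 h, short against the 2.5 h of the run.

A neighbour flask, the same as teal but with 0.380 equiv of second end groups, has an excess of −0.120, so the straight rise has no height and 0.200 /h gives no isomer. That flask gave 0.993%, with links at 4.72%.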